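## The problem

Ascomindone B (29) is a 2,3-diarylinden-1-one in which ring C is fused to the five-membered enone, C2 carries ring B, ring B is tied through a diaryl ether oxygen to the salicylate ring A, and C3 carries the orcinol-derived ring D. The hardest bond is the tetrasubstituted C2=C3 alkene: C2 holds ring B with an aryloxy group in its ortho position, and C3 holds ring D with two ortho oxygens and lies next to the C4 oxygen of ring C, so any method that joins a finished aryl group to a finished indenone must work at a very crowded carbon. The diaryl ether is the second crowded site, because its oxygen is flanked on ring B by the indenone carbon and an oxygen, and on ring A by the ester. The target has no stereocentre, and the two that appear in passing at C2 and C3 of hydroxyindanone 26 are made in one event and erased in one event, so only their relative configuration matters, and only for the mode of elimination. Five free phenols on electron-rich rings, a reducible and electrophilic indenone double bond and a methyl ester beside a phenol rule out hydrogenolysis, hard Lewis acids and strong nucleophiles at the end, and two aryl methyl ethers must survive whatever frees the phenols. The enabling feature is that C3 can be carried as a diarylmethane CH2 that bears ring D and sits on ring C ortho to the carbon that becomes C1. If C1 and C2 are present as a 1,2-diketone, the doubly benzylic hydrogen lies within reach of the excited carbonyl and light can close C2–C3.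

## Retrosynthesis

**29 from 28.** The five phenol O–H bonds are traced back to methoxymethyl (MOM) ethers. MOM is preferred to benzyl, whose hydrogenolysis would endanger the indenone alkene, and to silyl ethers, which do not direct lithiation and are base-labile on phenols. The forward step needs only dilute acid in methanol, which leaves the aryl methyl ethers, the methyl ester and the enone alone.

**28 from 26.** The C2=C3 alkene is traced back by formal addition of water to the tertiary α-ketol 26 (hydroxyl on C2, hydrogen on C3). The two crowded alkene carbons thus become sp3 carbons joined by a C–C bond-forming step, and the alkene itself is left to an elimination driven by conjugation with the C1 ketone and both aryl rings. Both diastereomers of 26 lead to the same 28.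

**26 from 25 (key disconnection).** The C2–C3 bond is cut. The neighbouring cuts are C2–ring B or C3–ring D, which mean cross-coupling of di-ortho-substituted partners at a preformed indenone, and C1–C7a, which means acylating ring C meta to both of its oxygens. All of these fight the crowding or the electronics. Cutting C2–C3 gives diketone 25, in which the two halves are held only by a two-carbon unit, and the forward reaction asks for nothing but light. It requires that only the diarylmethane hydrogen is transferred and that only the diketone absorbs.

**25 from 24, and 24 from 23 and 13.** The diketone is taken back to diarylalkyne 24, which is inert and unhindered to assemble. The alkyne is cut at its bond to ring C, giving terminal alkyne 23 (rings A and B) and aryl bromide 13 (rings C and D), two halves of similar size. The forward steps are a Sonogashira coupling at a bromide that has one ortho substituent, and an oxidation that must spare the diarylmethane CH2.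

**13 from 2 and 10.** The CH2–ring D bond is cut. Ring D arrives as the aryl nucleophile obtained by lithiation of 2 between its two MOM ethers, and ring C as benzylic bromide 10. The neighbouring option, addition of aryllithium 11 to aldehyde 8 followed by deoxygenation, is one step shorter but needs an acidic ionic reduction in the presence of three MOM ethers. The copper-mediated benzylation stays neutral. Bromide 10 goes back through alcohol 9, aldehyde 8 and phenol 7 to aldehyde 5 and to 1-bromo-3,5-dimethoxybenzene (3). The bromine of 3 fixes the formylation site and later serves the Sonogashira coupling, and the aldehyde directs the selective demethylation. Compound 2 comes from orcinol (1).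

**23 from 22, 22 from 20 and 21, and 20 from 19 and 17.** The ethynyl group is taken back to the bromide of 20 and ethynyltrimethylsilane (21). The ring B hydroxyl next to the ether oxygen is taken back to the aldehyde of 17 by a Baeyer–Villiger retron. The formyl group therefore does double duty: it activates the ether-forming step and then becomes the oxygen.

**17 from 15 and 16, and 15 from 14.** The ether is cut on the ring B side. The ring B carbon can be activated for substitution by an ortho formyl group in fluoride 16. The ring A carbon could be activated only by an ester twisted out of conjugation by two ortho groups. The forward reaction is an addition–elimination by the phenoxide of 15, the mono-MOM ether of commercial methyl 2,6-dihydroxy-4-methylbenzoate (14).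

## Roads not taken

Alternative 1: Ring A is built last on the ether oxygen. With the ester-bearing ring carbon as C1 and the hydroxyl-bearing carbon as C2, the cut runs through ring A bonds C1–C2 and C5–C6. In the forward direction the silyl ketene acetal diene [(1-methoxy-3-methylbuta-1,3-dien-1-yl)oxy]trimethylsilane A2 adds across the triple bond of the aryl ynol ether ester methyl 3-[2-(benzyloxy)-6-(dimethoxymethyl)-4-methoxyphenoxy]prop-2-ynoate A1. The adduct then sheds the silyl and methoxy groups of its former acetal carbon and enolizes to the salicylate methyl 2-[2-(benzyloxy)-6-(dimethoxymethyl)-4-methoxyphenoxy]-6-hydroxy-4-methylbenzoate A3.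
- Merits: the crowded ether oxygen is attached to a small propiolate before ring A exists, and the polarity of both partners fixes the regiochemistry.
- Weak points: the aryloxypropiolate A1 is a delicate, multi-step reagent and, as a push–pull alkyne, a sluggish dienophile. Salicylate A3 is only the ring A–ring B half, so the C2=C3 problem is untouched.
- Comparison: for the hindered ether alone this road is probably stronger than step 9, which must push an ester-flanked phenoxide onto a fluoride deactivated by a para methoxy group. The chosen plan sets against it that ring A is bought ready-made and that its key step is spent on the bond no purchase can supply.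

Alternative 2: The indenone carbonyl carbon is excised, cutting C1–C2 and C1–C7a, and the remainder is traced to the benzofuran 4-bromo-6-methoxy-2-[5-methoxy-3-(methoxymethoxy)-2-(triisopropylsilyloxy)phenyl]-3-[2,6-bis(methoxymethoxy)-4-methylphenyl]-1-benzofuran A4. In the forward direction an arene radical-anion reductant cleaves the furan O–C2 bond and converts the bromide into an aryllithium. Carboxylation then lets the one added carbon bond to both carbanions, giving the hydroxyindenone 4-hydroxy-6-methoxy-2-[5-methoxy-3-(methoxymethoxy)-2-(triisopropylsilyloxy)phenyl]-3-[2,6-bis(methoxymethoxy)-4-methylphenyl]inden-1-one A5.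
- Merits: a 2,3-diarylbenzofuran such as A4 is quick to assemble, and the core arrives at the final oxidation level with the C4 hydroxyl already free and no dehydration step.
- Weak points: two different carbanions must be generated and kept alive together. Ring closure by attack of an organolithium on a lithium carboxylate within such a dianion has no close model. The indenone A5 is more easily reduced than benzofuran A4. The ring B oxygen of A5 is a hindered silyl-protected phenol beside the indenone, so the most crowded C–O bond is left for the end.
- Comparison: this road reaches the core in fewer steps. The chosen plan offers in exchange a ring closure of a known type under neutral conditions and an ether made early on simple partners.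

Alternative 3: Ring D is built on C3. The cut runs through the two ring D bonds that join its ipso carbon to the silyloxy-bearing carbon and its benzyloxy-bearing carbon to the neighbouring CH. In the forward direction the pyrone 6-[(tert-butyldimethylsilyl)oxy]-4-methyl-2H-pyran-2-one A7 adds across the benzyloxyethynyl group of the indenone methyl 2-(benzyloxy)-6-{2-(benzyloxy)-6-[4-(benzyloxy)-3-[(benzyloxy)ethynyl]-6-methoxy-1-oxo-1H-inden-2-yl]-4-methoxyphenoxy}-4-methylbenzoate A6. The bicyclic lactone then decarboxylates to the protected target A8, which is Ascomindone B with four benzyl ethers and one ring D tert-butyldimethylsilyl ether.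
- Merits: the crowded C3–aryl bond is never made by coupling, the polarity of the ynol ether and the pyrone sets the regiochemistry, and the approach is convergent and late-stage.
- Weak points: indenone A6 combines a heat- and acid-sensitive ynol ether with an enone double bond that is itself a dienophile, while pyrone cycloadditions need heat. Pyrone A7 is labile. The four benzyl ethers of A8 must be removed beside a reducible alkene. Indenone A6 already presupposes an indenone synthesis with ring B in place.
- Comparison: this road addresses the steric problem at C3 more directly than any coupling. The chosen plan answers it differently, bringing ring D in as lithiated orcinol ether at the diarylmethane stage, where the crowding does not yet exist, with chemistry that is known for each step.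

Key step: step 16

Remark: aldehyde 16 is treated as a purchasable halogenated benzaldehyde building block.
Remark: 26 may form as two diastereomers; the trans-diaryl racemate is the one entered in the list, and either isomer is carried on to 28.

## Route

Step 1
Reactants: 1 orcinol (5-methylbenzene-1,3-diol)
Product: 2 1,3-bis(methoxymethoxy)-5-methylbenzene
Conditions: MOMCl (2.5 equiv), i-Pr2NEt, CH2Cl2, 0 °C to rt
Reagents that add atoms: chloromethyl methyl ether (MOMCl), COCCl
Why: Double O-alkylation of the phenols (Williamson-type acetal ether formation); the two MOM ethers later direct lithiation to the carbon between them and are removed by the final acidic methanolysis.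

Step 2
Reactants: 3 1-bromo-3,5-dimethoxybenzene
Product: 5 2-bromo-4,6-dimethoxybenzaldehyde, via aryl iminium chloride 4 (not isolated)
Conditions: POCl3, DMF, 0 °C to 90 °C; then H2O
Reagents that add atoms: N,N-dimethylformamide, CN(C)C=O; water, O
Why: Vilsmeier–Haack formylation; the chloroiminium electrophile attacks the carbon para to one methoxy group and ortho to the other, the position between the two methoxy groups being more hindered, and water hydrolyses iminium salt 4 to the aldehyde.

Step 3
Reactants: 5 2-bromo-4,6-dimethoxybenzaldehyde
Product: 7 2-bromo-6-hydroxy-4-methoxybenzaldehyde, via aryloxydichloroborane 6 (not isolated)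
Conditions: BCl3 (1.2 equiv), CH2Cl2, −78 °C to 0 °C; then H2O
Reagents that add atoms: none
Why: Chelation-controlled ether cleavage: BCl3 binds the aldehyde oxygen and the neighbouring methoxy oxygen, chloride removes only that methyl group, and hydrolysis of 6 frees the phenol while the para methoxy group stays.

Step 4
Reactants: 7 2-bromo-6-hydroxy-4-methoxybenzaldehyde
Product: 8 2-bromo-4-methoxy-6-(methoxymethoxy)benzaldehyde
Conditions: MOMCl, i-Pr2NEt, CH2Cl2, 0 °C to rt
Reagents that add atoms: chloromethyl methyl ether (MOMCl), COCCl
Why: O-alkylation of the hydrogen-bonded phenol (acetal protection); the MOM ether matches the other phenol masks and tolerates hydride, copper and palladium chemistry.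

Step 5
Reactants: 8 2-bromo-4-methoxy-6-(methoxymethoxy)benzaldehyde
Product: 9 [2-bromo-4-methoxy-6-(methoxymethoxy)phenyl]methanol
Conditions: NaBH4, MeOH, 0 °C
Reagents that add atoms: none
Why: Borohydride reduction of an aryl aldehyde to the benzylic alcohol; the aryl bromide and the acetal are inert.

Step 6
Reactants: 9 [2-bromo-4-methoxy-6-(methoxymethoxy)phenyl]methanol
Product: 10 1-bromo-2-(bromomethyl)-5-methoxy-3-(methoxymethoxy)benzene
Conditions: CBr4, PPh3, CH2Cl2, 0 °C; used at once
Reagents that add atoms: tetrabromomethane, BrC(Br)(Br)Br
Why: Appel bromination under neutral conditions, chosen so that the acid-labile MOM ether and the electron-rich ring never meet HBr.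

Step 7
Reactants: 2 1,3-bis(methoxymethoxy)-5-methylbenzene; 10 1-bromo-2-(bromomethyl)-5-methoxy-3-(methoxymethoxy)benzene
Product: 13 2-{[2-bromo-4-methoxy-6-(methoxymethoxy)phenyl]methyl}-1,3-bis(methoxymethoxy)-5-methylbenzene, via aryllithium 11 (not isolated), via arylcopper 12 (not isolated)
Conditions: n-BuLi, THF, 0 °C; CuI (1.05 equiv), −40 °C; then 10, −40 °C to rt
Reagents that add atoms: none
Why: Directed ortho-lithiation of 2 at the carbon flanked by both MOM ethers, transmetalation to copper to suppress halogen–lithium exchange with the two bromides of 10, then SN2 benzylation of arylcopper 12; the aryl bromide of 10 does not react with the organocopper.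

Step 8
Reactants: 14 methyl 2,6-dihydroxy-4-methylbenzoate
Product: 15 methyl 2-hydroxy-6-(methoxymethoxy)-4-methylbenzoate
Conditions: MOMCl (1.05 equiv), i-Pr2NEt, CH2Cl2, 0 °C
Reagents that add atoms: chloromethyl methyl ether (MOMCl), COCCl
Why: Mono-protection by O-alkylation: once the first phenol is masked, the second is locked in a hydrogen bond to the ester carbonyl and reacts much more slowly, so one equivalent should stop at 15.

Step 9
Reactants: 15 methyl 2-hydroxy-6-(methoxymethoxy)-4-methylbenzoate; 16 3-bromo-2-fluoro-5-methoxybenzaldehyde
Product: 17 methyl 2-(2-bromo-6-formyl-4-methoxyphenoxy)-6-(methoxymethoxy)-4-methylbenzoate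
Conditions: K2CO3, DMF, 100 °C
Reagents that add atoms: none
Why: Nucleophilic aromatic substitution (addition–elimination, SNAr): the phenoxide of 15 adds to the fluorine-bearing carbon, the Meisenheimer intermediate is stabilised by the ortho formyl group, and fluoride leaves; the bromide is meta to the formyl group and is not displaced.

Step 10
Reactants: 17 methyl 2-(2-bromo-6-formyl-4-methoxyphenoxy)-6-(methoxymethoxy)-4-methylbenzoate
Product: 19 methyl 2-(2-bromo-6-hydroxy-4-methoxyphenoxy)-6-(methoxymethoxy)-4-methylbenzoate, via aryl formate 18 (not isolated)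
Conditions: mCPBA, CH2Cl2, rt; then K2CO3 (cat.), MeOH, 0 °C
Reagents that add atoms: 3-chloroperoxybenzoic acid (mCPBA), OOC(=O)c1cccc(Cl)c1
Why: Baeyer–Villiger (Dakin-type) oxidation: the peracid adduct of the aldehyde rearranges with migration of the aryl group, which carries the ortho aryloxy donor, to formate 18, and mild methanolysis frees the phenol; the ring A methyl ester is unchanged in methanol.

Step 11
Reactants: 19 methyl 2-(2-bromo-6-hydroxy-4-methoxyphenoxy)-6-(methoxymethoxy)-4-methylbenzoate
Product: 20 methyl 2-[2-bromo-4-methoxy-6-(methoxymethoxy)phenoxy]-6-(methoxymethoxy)-4-methylbenzoate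
Conditions: MOMCl, i-Pr2NEt, CH2Cl2, 0 °C to rt
Reagents that add atoms: chloromethyl methyl ether (MOMCl), COCCl
Why: O-alkylation (acetal protection) of the new phenol, which would otherwise be oxidised by permanganate and would quench the excited diketone.

Step 12
Reactants: 20 methyl 2-[2-bromo-4-methoxy-6-(methoxymethoxy)phenoxy]-6-(methoxymethoxy)-4-methylbenzoate; 21 ethynyltrimethylsilane
Product: 22 methyl 2-{4-methoxy-2-(methoxymethoxy)-6-[(trimethylsilyl)ethynyl]phenoxy}-6-(methoxymethoxy)-4-methylbenzoate
Conditions: Pd(PPh3)2Cl2 (5 mol%), CuI (10 mol%), Et3N, DMF, 80 °C, sealed vessel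
Reagents that add atoms: none
Why: Sonogashira coupling: zerovalent palladium inserts into the aryl bromide, the copper acetylide transmetalates and reductive elimination forms the aryl–alkyne bond; the silyl group keeps the alkyne monofunctional.

Step 13
Reactants: 22 methyl 2-{4-methoxy-2-(methoxymethoxy)-6-[(trimethylsilyl)ethynyl]phenoxy}-6-(methoxymethoxy)-4-methylbenzoate
Product: 23 methyl 2-[2-ethynyl-4-methoxy-6-(methoxymethoxy)phenoxy]-6-(methoxymethoxy)-4-methylbenzoate
Conditions: K2CO3 (cat.), MeOH, rt
Reagents that add atoms: none
Why: Methoxide-catalysed protodesilylation of the alkynylsilane; the methyl ester (in methanol) and the MOM ethers are stable.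

Step 14
Reactants: 23 methyl 2-[2-ethynyl-4-methoxy-6-(methoxymethoxy)phenoxy]-6-(methoxymethoxy)-4-methylbenzoate; 13 2-{[2-bromo-4-methoxy-6-(methoxymethoxy)phenyl]methyl}-1,3-bis(methoxymethoxy)-5-methylbenzene
Product: 24 methyl 2-{2-[(2-{[2,6-bis(methoxymethoxy)-4-methylphenyl]methyl}-5-methoxy-3-(methoxymethoxy)phenyl)ethynyl]-4-methoxy-6-(methoxymethoxy)phenoxy}-6-(methoxymethoxy)-4-methylbenzoate
Conditions: PdCl2(MeCN)2 (5 mol%), XPhos (15 mol%), Cs2CO3, MeCN, 80 °C
Reagents that add atoms: none
Why: Copper-free Sonogashira coupling: the bulky electron-rich phosphine lets zerovalent palladium insert into the ortho-substituted bromide of 13, and leaving out copper avoids oxidative dimerisation of 23; neither partner has a free ortho heteroatom that could cyclise onto the alkyne.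

Step 15
Reactants: 24 the diarylalkyne of step 14
Product: 25 methyl 2-{2-[2-(2-{[2,6-bis(methoxymethoxy)-4-methylphenyl]methyl}-5-methoxy-3-(methoxymethoxy)phenyl)-2-oxoacetyl]-4-methoxy-6-(methoxymethoxy)phenoxy}-6-(methoxymethoxy)-4-methylbenzoate
Conditions: KMnO4, NaHCO3, MgSO4, acetone/H2O, 0 °C to rt
Reagents that add atoms: potassium permanganate, [K+].[O-][Mn](=O)(=O)=O
Why: Permanganate oxidation of a diarylalkyne to the benzil under buffered neutral conditions (cycloaddition of permanganate to the triple bond, then further oxidation of the manganate ester); ethers, ester and acetals are inert and the buffer keeps hydroxide away from the diketone.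

Step 16
Reactants: 25 the 1,2-diketone of step 15
Product: 26 methyl 2-{2-[(2S*,3S*)-3-[2,6-bis(methoxymethoxy)-4-methylphenyl]-2-hydroxy-6-methoxy-4-(methoxymethoxy)-1-oxo-2,3-dihydro-1H-inden-2-yl]-4-methoxy-6-(methoxymethoxy)phenoxy}-6-(methoxymethoxy)-4-methylbenzoate (racemic, ring B and ring D trans)
Conditions: hν (blue LEDs, 420–450 nm), degassed PhH (0.01 M), rt
Reagents that add atoms: none
Why: Absorption in the n,π* band of the 1,2-diketone and intersystem crossing give the triplet diketone, whose C2 carbonyl oxygen abstracts a hydrogen from the ortho CH2 group through a seven-membered transition state (abstraction by the C1 oxygen through a six-membered one gives the photoenol, which reaches the same product by intramolecular aldol addition). The resulting 1,5-biradical, a ketyl radical at C2 and a diarylmethyl radical at C3, recombines after spin inversion to form the C2–C3 bond. The closest known reaction type is the Norrish–Yang photocyclization of ortho-alkylphenyl 1,2-diketones such as 1-(2-methylphenyl)propane-1,2-dione and 2-methylbenzil to 2-hydroxyindan-1-ones. The one ring that closes is the five-membered ring, by radical–radical recombination between C2 and C3 (in the photoenol path a 5-exo-trig attack of the dienol carbon on the C2 carbonyl). C2 and C3 become stereocentres in that bond formation under substrate control: the biradical should collapse through the rotamer that keeps ring B and ring D on opposite faces, giving mainly the trans racemate, and no absolute control is needed because both centres vanish in step 17. The step needs site selectivity in the hydrogen transfer, and geometry secures it: only the diarylmethane CH2 is ortho to the diketone, the MOM CH2 groups are meta to the carbonyl-bearing carbons or on remote rings, and the ortho substituent of the ring B carbonyl is an aryloxy group with no abstractable hydrogen. It also needs a photostable product, which the wavelength secures because above 400 nm only the diketone absorbs, and degassing keeps oxygen from intercepting the triplet and the biradical.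

Step 17
Reactants: 26 the 2-hydroxyindan-1-one of step 16
Product: 28 methyl 2-{2-[3-[2,6-bis(methoxymethoxy)-4-methylphenyl]-6-methoxy-4-(methoxymethoxy)-1-oxo-1H-inden-2-yl]-4-methoxy-6-(methoxymethoxy)phenoxy}-6-(methoxymethoxy)-4-methylbenzoate, via chlorosulfite ester 27 (not isolated)
Conditions: SOCl2, pyridine, CH2Cl2, 0 °C to rt
Reagents that add atoms: none
Why: Dehydration of a tertiary alcohol through its chlorosulfite 27: in the trans-diaryl isomer the C3 hydrogen is anti to the leaving group, pyridine removes it in an E2 step, and conjugation of the new alkene with the ketone and both aryl rings drives the elimination; pyridine also buffers the HCl that would attack the MOM ethers.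

Step 18
Reactants: 28 the penta-MOM indenone of step 17
Product: 29 Ascomindone B, methyl 2-{2-[3-(2,6-dihydroxy-4-methylphenyl)-4-hydroxy-6-methoxy-1-oxo-1H-inden-2-yl]-6-hydroxy-4-methoxyphenoxy}-6-hydroxy-4-methylbenzoate
Conditions: HCl (3 M aq), MeOH, 45 °C
Reagents that add atoms: none
Why: Acid-catalysed methanolysis of the five aryl MOM acetals (oxocarbenium cleavage, the formaldehyde unit leaving as dimethoxymethane); aryl methyl ethers, the methyl ester and the indenone are stable to dilute HCl in methanol.

## Compound list

1 | orcinol (5-methylbenzene-1,3-diol) | Cc1cc(O)cc(O)c1 | starting material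
2 | 1,3-bis(methoxymethoxy)-5-methylbenzene | COCOc1cc(C)cc(OCOC)c1 | intermediate
3 | 1-bromo-3,5-dimethoxybenzene | COc1cc(Br)cc(OC)c1 | starting material
4 | [(2-bromo-4,6-dimethoxyphenyl)methylidene]dimethylammonium chloride | C[N+](C)=Cc1c(Br)cc(OC)cc1OC.[Cl-] | intermediate (not isolated)
5 | 2-bromo-4,6-dimethoxybenzaldehyde | O=Cc1c(Br)cc(OC)cc1OC | intermediate
6 | (3-bromo-2-formyl-5-methoxyphenoxy)dichloroborane | O=Cc1c(Br)cc(OC)cc1OB(Cl)Cl | intermediate (not isolated)
7 | 2-bromo-6-hydroxy-4-methoxybenzaldehyde | O=Cc1c(Br)cc(OC)cc1O | intermediate
8 | 2-bromo-4-methoxy-6-(methoxymethoxy)benzaldehyde | O=Cc1c(Br)cc(OC)cc1OCOC | intermediate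
9 | [2-bromo-4-methoxy-6-(methoxymethoxy)phenyl]methanol | OCc1c(Br)cc(OC)cc1OCOC | intermediate
10 | 1-bromo-2-(bromomethyl)-5-methoxy-3-(methoxymethoxy)benzene | BrCc1c(Br)cc(OC)cc1OCOC | intermediate
11 | [2,6-bis(methoxymethoxy)-4-methylphenyl]lithium | [Li]c1c(OCOC)cc(C)cc1OCOC | intermediate (not isolated)
12 | [2,6-bis(methoxymethoxy)-4-methylphenyl]copper | [Cu]c1c(OCOC)cc(C)cc1OCOC | intermediate (not isolated)
13 | 2-{[2-bromo-4-methoxy-6-(methoxymethoxy)phenyl]methyl}-1,3-bis(methoxymethoxy)-5-methylbenzene | COc1cc(Br)c(Cc2c(OCOC)cc(C)cc2OCOC)c(OCOC)c1 | intermediate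
14 | methyl 2,6-dihydroxy-4-methylbenzoate | COC(=O)c1c(O)cc(C)cc1O | starting material
15 | methyl 2-hydroxy-6-(methoxymethoxy)-4-methylbenzoate | COC(=O)c1c(O)cc(C)cc1OCOC | intermediate
16 | 3-bromo-2-fluoro-5-methoxybenzaldehyde | O=Cc1cc(OC)cc(Br)c1F | starting material
17 | methyl 2-(2-bromo-6-formyl-4-methoxyphenoxy)-6-(methoxymethoxy)-4-methylbenzoate | COC(=O)c1c(OCOC)cc(C)cc1Oc1c(Br)cc(OC)cc1C=O | intermediate
18 | methyl 2-[2-bromo-6-(formyloxy)-4-methoxyphenoxy]-6-(methoxymethoxy)-4-methylbenzoate | COC(=O)c1c(OCOC)cc(C)cc1Oc1c(Br)cc(OC)cc1OC=O | intermediate (not isolated)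
19 | methyl 2-(2-bromo-6-hydroxy-4-methoxyphenoxy)-6-(methoxymethoxy)-4-methylbenzoate | COC(=O)c1c(OCOC)cc(C)cc1Oc1c(Br)cc(OC)cc1O | intermediate
20 | methyl 2-[2-bromo-4-methoxy-6-(methoxymethoxy)phenoxy]-6-(methoxymethoxy)-4-methylbenzoate | COC(=O)c1c(OCOC)cc(C)cc1Oc1c(Br)cc(OC)cc1OCOC | intermediate
21 | ethynyltrimethylsilane | C#C[Si](C)(C)C | starting material
22 | methyl 2-{4-methoxy-2-(methoxymethoxy)-6-[(trimethylsilyl)ethynyl]phenoxy}-6-(methoxymethoxy)-4-methylbenzoate | COC(=O)c1c(OCOC)cc(C)cc1Oc1c(C#C[Si](C)(C)C)cc(OC)cc1OCOC | intermediate
23 | methyl 2-[2-ethynyl-4-methoxy-6-(methoxymethoxy)phenoxy]-6-(methoxymethoxy)-4-methylbenzoate | COC(=O)c1c(OCOC)cc(C)cc1Oc1c(C#C)cc(OC)cc1OCOC | intermediate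
24 | methyl 2-{2-[(2-{[2,6-bis(methoxymethoxy)-4-methylphenyl]methyl}-5-methoxy-3-(methoxymethoxy)phenyl)ethynyl]-4-methoxy-6-(methoxymethoxy)phenoxy}-6-(methoxymethoxy)-4-methylbenzoate | COC(=O)c1c(OCOC)cc(C)cc1Oc1c(OCOC)cc(OC)cc1C#Cc1cc(OC)cc(OCOC)c1Cc1c(OCOC)cc(C)cc1OCOC | intermediate
25 | methyl 2-{2-[2-(2-{[2,6-bis(methoxymethoxy)-4-methylphenyl]methyl}-5-methoxy-3-(methoxymethoxy)phenyl)-2-oxoacetyl]-4-methoxy-6-(methoxymethoxy)phenoxy}-6-(methoxymethoxy)-4-methylbenzoate | COC(=O)c1c(OCOC)cc(C)cc1Oc1c(OCOC)cc(OC)cc1C(=O)C(=O)c1cc(OC)cc(OCOC)c1Cc1c(OCOC)cc(C)cc1OCOC | intermediate (precursor of the key step)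
26 | methyl 2-{2-[(2S*,3S*)-3-[2,6-bis(methoxymethoxy)-4-methylphenyl]-2-hydroxy-6-methoxy-4-(methoxymethoxy)-1-oxo-2,3-dihydro-1H-inden-2-yl]-4-methoxy-6-(methoxymethoxy)phenoxy}-6-(methoxymethoxy)-4-methylbenzoate, racemic, ring B and ring D trans (one enantiomer drawn) | O=C1c2cc(OC)cc(OCOC)c2[C@@H](c2c(OCOC)cc(C)cc2OCOC)[C@]1(O)c1cc(OC)cc(OCOC)c1Oc1cc(C)cc(OCOC)c1C(=O)OC | intermediate (product of the key step)
27 | chlorosulfite ester of 26 (O–S(O)Cl on C2, racemic, both configurations at sulfur) | O=C1c2cc(OC)cc(OCOC)c2[C@@H](c2c(OCOC)cc(C)cc2OCOC)[C@]1(OS(Cl)=O)c1cc(OC)cc(OCOC)c1Oc1cc(C)cc(OCOC)c1C(=O)OC | intermediate (not isolated)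
28 | methyl 2-{2-[3-[2,6-bis(methoxymethoxy)-4-methylphenyl]-6-methoxy-4-(methoxymethoxy)-1-oxo-1H-inden-2-yl]-4-methoxy-6-(methoxymethoxy)phenoxy}-6-(methoxymethoxy)-4-methylbenzoate | COC(=O)c1c(OCOC)cc(C)cc1Oc1c(OCOC)cc(OC)cc1C1=C(c2c(OCOC)cc(C)cc2OCOC)c2c(OCOC)cc(OC)cc2C1=O | intermediate
29 | Ascomindone B | COC(=O)c1c(O)cc(C)cc1Oc1c(O)cc(OC)cc1C1=C(c2c(O)cc(C)cc2O)c2c(O)cc(OC)cc2C1=O | target

## Step count and uncertain steps

Total step count: 18. Longest linear sequence: 11 steps (steps 8 to 18 from 14; the ring C branch, steps 2 to 7 followed by 14 to 18, is equally long).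

Risk at step 16 (key step): the crowded diarylmethane group may be twisted away from the diketone, so that hydrogen transfer is inefficient. The biradical or photoenol may revert to 25, hydrogen donors may reduce the triplet, or 26 may be photolysed further. The fallback closes the same bond in the ground state and sets out from 25. The CH2 hydrogen is a vinylogous α-hydrogen of the C1 ketone and is flanked by two aryl groups. KN(SiMe3)2 in THF at −78 °C should give the extended enolate, whose benzylic carbon adds to the C2 carbonyl in an intramolecular aldol reaction. This returns to the route at 26 and makes no new compound, which the entry F0 records.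

Risk at step 7: the electron-rich benzylic bromide 10 may ionise or alkylate itself before it meets the organocopper. Incomplete transmetalation may allow halogen–lithium exchange and homocoupling, and substitution between two di-ortho-substituted partners may be slow. The fallback sets out from 8 and 2. Aryllithium 11 is added to aldehyde 8 at −78 °C to give the racemic carbinol [2-bromo-4-methoxy-6-(methoxymethoxy)phenyl][2,6-bis(methoxymethoxy)-4-methylphenyl]methanol F1. Ionic hydrogenation (Et3SiH, CF3CO2H, CH2Cl2, −40 °C, quenched cold with Et3N) then removes the doubly benzylic hydroxyl and returns to the route at 13.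

Risk at step 9: substitution may be slow, because the fluorine-bearing carbon carries a para methoxy donor and the nucleophile is an ester-flanked, hydrogen-bonded phenoxide. At the temperature then needed, transfer of the ester methyl group to phenoxide and erosion of the MOM group become competitive. The fallback sets out from 15 and replaces addition–elimination by a copper-catalysed Ullmann ether coupling. Phenol 15 is coupled with the iodo counterpart of 16, 3-bromo-2-iodo-5-methoxybenzaldehyde F2, using CuI, picolinic acid and K3PO4 in DMSO at 90 °C. The iodide ortho to the formyl group should react in preference to the bromide, and the route is rejoined at 17.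

Risk at step 15: permanganate may over-oxidise, either by cleaving the diketone to two benzoic acids or by attacking the doubly benzylic CH2, or the hindered alkyne may react too slowly. The fallback sets out from 24. Semi-hydrogenation (H2, Pd/CaCO3 poisoned with Pb(OAc)2, quinoline) gives the (Z)-stilbene methyl 2-{2-[(Z)-2-(2-{[2,6-bis(methoxymethoxy)-4-methylphenyl]methyl}-5-methoxy-3-(methoxymethoxy)phenyl)ethenyl]-4-methoxy-6-(methoxymethoxy)phenoxy}-6-(methoxymethoxy)-4-methylbenzoate F3. Syn-dihydroxylation of this stilbene (OsO4 cat., N-methylmorpholine N-oxide) gives the racemic diol methyl 2-{2-[(1R*,2S*)-2-(2-{[2,6-bis(methoxymethoxy)-4-methylphenyl]methyl}-5-methoxy-3-(methoxymethoxy)phenyl)-1,2-dihydroxyethyl]-4-methoxy-6-(methoxymethoxy)phenoxy}-6-(methoxymethoxy)-4-methylbenzoate F4. Swern oxidation of both carbinols (DMSO, (COCl)2, Et3N, −78 °C) returns to the route at 25.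

Risk at step 17: sulfinylation of the hindered tertiary alcohol may be slow. The cis-diaryl diastereomer has no hydrogen anti to the leaving group and may fail to eliminate, or may be substituted by chloride. The fallback sets out from 26 and uses a stepwise carbanion elimination that is indifferent to relative configuration. The alcohol is acylated with trifluoroacetic anhydride, pyridine and DMAP to the 2-(trifluoroacetoxy)indan-1-one F5, the C2 trifluoroacetate of 26. DBU in THF then removes the C3 hydrogen, which is a vinylogous α-hydrogen of the C1 ketone, and the extended enolate expels trifluoroacetate (E1cB). This returns to the route at 28.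

## Further compounds

F0 | step 16 | none | none
F1 | step 7 | [2-bromo-4-methoxy-6-(methoxymethoxy)phenyl][2,6-bis(methoxymethoxy)-4-methylphenyl]methanol (racemic) | COc1cc(Br)c(C(O)c2c(OCOC)cc(C)cc2OCOC)c(OCOC)c1
F2 | step 9 | 3-bromo-2-iodo-5-methoxybenzaldehyde | O=Cc1cc(OC)cc(Br)c1I
F3 | step 15 | methyl 2-{2-[(Z)-2-(2-{[2,6-bis(methoxymethoxy)-4-methylphenyl]methyl}-5-methoxy-3-(methoxymethoxy)phenyl)ethenyl]-4-methoxy-6-(methoxymethoxy)phenoxy}-6-(methoxymethoxy)-4-methylbenzoate | COC(=O)c1c(OCOC)cc(C)cc1Oc1c(OCOC)cc(OC)cc1/C=C\c1cc(OC)cc(OCOC)c1Cc1c(OCOC)cc(C)cc1OCOC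
F4 | step 15 | methyl 2-{2-[(1R*,2S*)-2-(2-{[2,6-bis(methoxymethoxy)-4-methylphenyl]methyl}-5-methoxy-3-(methoxymethoxy)phenyl)-1,2-dihydroxyethyl]-4-methoxy-6-(methoxymethoxy)phenoxy}-6-(methoxymethoxy)-4-methylbenzoate (racemic, one enantiomer drawn) | COC(=O)c1c(OCOC)cc(C)cc1Oc1c(OCOC)cc(OC)cc1[C@@H](O)[C@@H](O)c1cc(OC)cc(OCOC)c1Cc1c(OCOC)cc(C)cc1OCOC
F5 | step 17 | C2 trifluoroacetate of 26 (racemic, trans-diaryl isomer drawn) | O=C1c2cc(OC)cc(OCOC)c2[C@@H](c2c(OCOC)cc(C)cc2OCOC)[C@]1(OC(=O)C(F)(F)F)c1cc(OC)cc(OCOC)c1Oc1cc(C)cc(OCOC)c1C(=O)OC
A1 | alternative 1 | methyl 3-[2-(benzyloxy)-6-(dimethoxymethyl)-4-methoxyphenoxy]prop-2-ynoate | COC(=O)C#COc1c(OCc2ccccc2)cc(OC)cc1C(OC)OC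
A2 | alternative 1 | [(1-methoxy-3-methylbuta-1,3-dien-1-yl)oxy]trimethylsilane | COC(O[Si](C)(C)C)=CC(C)=C
A3 | alternative 1 | methyl 2-[2-(benzyloxy)-6-(dimethoxymethyl)-4-methoxyphenoxy]-6-hydroxy-4-methylbenzoate | COC(=O)c1c(O)cc(C)cc1Oc1c(OCc2ccccc2)cc(OC)cc1C(OC)OC
A4 | alternative 2 | 4-bromo-6-methoxy-2-[5-methoxy-3-(methoxymethoxy)-2-(triisopropylsilyloxy)phenyl]-3-[2,6-bis(methoxymethoxy)-4-methylphenyl]-1-benzofuran | COc1cc(Br)c2c(c1)oc(-c1cc(OC)cc(OCOC)c1O[Si](C(C)C)(C(C)C)C(C)C)c2-c1c(OCOC)cc(C)cc1OCOC
A5 | alternative 2 | 4-hydroxy-6-methoxy-2-[5-methoxy-3-(methoxymethoxy)-2-(triisopropylsilyloxy)phenyl]-3-[2,6-bis(methoxymethoxy)-4-methylphenyl]inden-1-one | O=C1C(c2cc(OC)cc(OCOC)c2O[Si](C(C)C)(C(C)C)C(C)C)=C(c2c(OCOC)cc(C)cc2OCOC)c2c(O)cc(OC)cc12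
A6 | alternative 3 | methyl 2-(benzyloxy)-6-{2-(benzyloxy)-6-[4-(benzyloxy)-3-[(benzyloxy)ethynyl]-6-methoxy-1-oxo-1H-inden-2-yl]-4-methoxyphenoxy}-4-methylbenzoate | COC(=O)c1c(OCc2ccccc2)cc(C)cc1Oc1c(OCc2ccccc2)cc(OC)cc1C1=C(C#COCc2ccccc2)c2c(OCc3ccccc3)cc(OC)cc2C1=O
A7 | alternative 3 | 6-[(tert-butyldimethylsilyl)oxy]-4-methyl-2H-pyran-2-one | O=c1cc(C)cc(O[Si](C)(C)C(C)(C)C)o1
A8 | alternative 3 | Ascomindone B with four benzyl ethers and one ring D tert-butyldimethylsilyl ether | COC(=O)c1c(OCc2ccccc2)cc(C)cc1Oc1c(OCc2ccccc2)cc(OC)cc1C1=C(c2c(OCc3ccccc3)cc(C)cc2O[Si](C)(C)C(C)(C)C)c2c(OCc3ccccc3)cc(OC)cc2C1=O
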